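Tuesday's charge of solid substrate was 4.00 times Friday's, while its target fraction at 6.00 min was smaller by a factor of 3.34, so target gained per litre moved far less than the charge.

| flask | solid substrate | remark | time |
|---|---|---|---|
| Friday's | 0.050 M | run made earlier |  |
| Tuesday's | 0.20 M | run made earlier |  |
| flask | 0.10 M |  | 8.0 min |

| run | time / min | target / % | starting material / % |
|---|---|---|---|
| Friday's | 0.500 | 3.9 | 3.0 |
| Friday's | 0.833 | 7.5 | 4.1 |
| Friday's | 1.33 | 11.1 | 8.6 |
| Friday's | 2.50 | 21.1 | 10.2 |
| Friday's | 4.00 | 35.1 | 13.5 |
| Friday's | 6.00 | 47.4 | 14.7 |
| Tuesday's | 1.00 | 3.1 | 1.4 |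
| Tuesday's | 2.00 | 6.7 | 1.6 |
| Tuesday's | 3.00 | 6.2 | 2.0 |
| Tuesday's | 4.00 | 8.3 | 2.9 |
| Tuesday's | 5.00 | 12.2 | 5.6 |
| Tuesday's | 6.00 | 14.2 | 3.5 |

(scatter of a reading: 1 percentage point)

- given per volume of solution although it is solid: solid substrate
- what was read earlier has a scatter of 1 percentage point, one standard deviation
- at the start none of the solid substrate is in solution
- starting material means what is dissolved; the solid is not counted in it
- starting material is what solid substrate becomes in solution

1. how much target there is at 8.0 min, in percent of the solid substrate charged
2. concentration of starting material in solution at 8.0 min, in percent of saturation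

1. We rescale each last target reading to the new charge and extend a straight line to 8.0 min. Friday's gives 31.6% and Tuesday's 37.9%. We commit to their mean, 34.7%.

2. We assume that target and starting material exchange quickly and keep a steady ratio (a quasi-equilibrium). Friday's last reading puts that ratio at 3.22, so starting material would be 10.8% of the charge.

3. The weak link is that single reading. We therefore define the split, target over starting material summed across Friday's last two readings, 2.93. Tuesday's last two give 2.90. Starting material in the new flask at 8.0 min becomes 11.8% of its charge. We have no reckoning of our own for saturation.

The forecast gives 34% (29% to 39%) for target and 47% (33% to 80%) of saturation, adding “This estimate is poorly determined”.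

The flask gives 30.6% target and 25.2% of saturation.

    isomer of the product ⇌ starting material (k = 0.00550 s⁻¹)
    starting material ⇌ target (K = 3.10, k = 0.0560 s⁻¹)
    2 starting material → self-condensation product (k = 0.0410 M⁻¹ s⁻¹)
    starting material ⇌ dormant form (K = 0.880, k = 0.00830 s⁻¹)
    solid substrate ⇌ starting material, rate k5*(cs5 - [starting material]) while solid is left; crystals form when [starting material] > cs5 (solubility = 43.0 mM, k = 0.00380 s⁻¹)
    target ⇌ isomer of the product (K = 0.600, k = 8.00 × 10⁻⁴ s⁻¹)

This flask has not come to rest at 8.0 min. Target over starting material in it then stands at 2.82 against our split of 2.93. A neighbour flask charged with 0.025 M shows 44.6% target at that time, so our split predicts 15.2% starting material there, and that flask holds 14.3%. Left ten times as long, to 80.0 min, this flask's solid substrate falls from 33.5% to 0% and its target over starting material reads 3.12. Its target, 30.6% at 8.0 min, stands at 41.4% at 16.0 min and at 25.7% at 80.0 min, while self-condensation product, counted by the two units it holds, climbs from 1.97% to 43.1%.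

All runs stem from a simulated flask from invented constants, noise included.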